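**Retrosynthetic overview**
- Last bond: O-acetylation of the free (S)-carbinol.
- Key disconnection: the bond between pyranone C-6 and the side chain. It is made by a desymmetrising vinylic substitution (conjugate addition–elimination) of one of the two equivalent MeO groups of 2,6-dimethoxy-3,5-dimethyl-4H-pyran-4-one by an unprotected, alkoxide-bearing C11 alkyllithium. The usual route (triketo ester carrying the chain, cyclisation, regioselective O-methylation) is not used.
- Side chain and stereocentre: (S)-propylene oxide is opened at CH2 by the Grignard reagent of 1-bromo-8-chlorooctane. The remaining chloride is the carbanion precursor, so no protecting group is needed.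
- Ring order: the only ring, the γ-pyranone, is made first as the symmetric dimethoxy compound by cyclodehydration of dimethyl 2,4-dimethyl-3-oxopentanedioate (from dimethyl 3-oxopentanedioate and MeI), before the chain is attached.

Assumption: the [C@H] centre of the given SMILES is (S) (C-2 of the undecyl chain), and commercial (S)-propylene oxide of at least 99% ee is used.

**Step 1**
Reactants: 1 dimethyl 3-oxopentanedioate
Product: 2 dimethyl 2,4-dimethyl-3-oxopentanedioate (mixture of diastereomers)
Conditions: MeI (2.2 equiv), K2CO3 (2.2 equiv), acetone, reflux; distillation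
Reagents that add atoms: iodomethane, CI
Why: Double SN2 C-alkylation of the doubly activated β-keto diester, one methyl at each α-carbon under mild carbonate base; the diastereomer mixture is irrelevant because both carbons become sp2 in step 2.

**Step 2**
Reactants: 2 dimethyl 2,4-dimethyl-3-oxopentanedioate
Product: 3 2,6-dimethoxy-3,5-dimethyl-4H-pyran-4-one
Conditions: oleum (H2SO4 with 20% SO3), 0 °C → rt; poured on ice
Reagents that add atoms: none
Why: Acid-mediated cyclodehydration in which one ester carbonyl oxygen attacks the other protonated ester group and SO3 binds the water irreversibly, so both ester carbons end up as the MeO-bearing carbons of the symmetric γ-pyranone (the same reaction type as the acid closure of 3,5-dioxo esters to 2-methoxy-4-pyranones).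

**Step 3**
Reactants: 4 1-bromo-8-chlorooctane; 5 (S)-2-methyloxirane ((S)-propylene oxide)
Product: 7 (2S)-11-chloroundecan-2-ol, via (8-chlorooctyl)magnesium bromide 6 (not isolated)
Conditions: Mg, I2 (cat.), THF, 35 °C; then CuI (5 mol%), 5 (1.2 equiv), THF, –30 → 0 °C; 1 M HCl
Reagents that add atoms: none
Why: Chemoselective Grignard formation at C–Br (C–Cl is inert to Mg under these conditions) followed by copper-catalysed SN2 opening of the epoxide at its unsubstituted CH2; no bond at the stereocentre is touched, so the (S) configuration of 5 is carried into 7.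

**Step 4**
Reactants: 7 (2S)-11-chloroundecan-2-ol; 3 2,6-dimethoxy-3,5-dimethyl-4H-pyran-4-one
Product: 11 2-[(10S)-10-hydroxyundecyl]-6-methoxy-3,5-dimethyl-4H-pyran-4-one, via lithium (2S)-11-chloroundecan-2-olate 8 (not isolated), via lithium (2S)-11-lithioundecan-2-olate 9 (not isolated), via dilithium 2-alkyl-2,6-dimethoxy-2H-pyran-4-olate adduct 10 (not isolated)
Conditions: n-BuLi (1.0 equiv), THF, –78 °C; LiDBB (lithium 4,4'-di-tert-butylbiphenylide, 2.1 equiv), THF, –78 °C; cannulated into 3 (1.5 equiv), THF, –78 → –30 °C; aq NH4Cl
Reagents that add atoms: none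
Why: Reductive lithiation of the primary chloride by the arene radical anion, with the hydroxyl masked as its lithium alkoxide, gives an O,C-dilithio reagent whose carbanion adds 1,4 to one of the two equivalent MeO-bearing carbons of 3 and expels LiOMe (conjugate addition–elimination, a vinylic nucleophilic substitution on a vinylogous carbonate); inverse addition to excess 3 suppresses double substitution and deprotonation of the new lateral CH2, and the remote stereocentre is not involved.

**Step 5**
Reactants: 11 2-[(10S)-10-hydroxyundecyl]-6-methoxy-3,5-dimethyl-4H-pyran-4-one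
Product: 12 (2S)-11-(6-methoxy-3,5-dimethyl-4-oxo-4H-pyran-2-yl)undecan-2-yl acetate
Conditions: Ac2O (1.5 equiv), pyridine, DMAP (cat.), CH2Cl2, 0 °C → rt
Reagents that add atoms: acetic anhydride, CC(=O)OC(C)=O
Why: DMAP-catalysed O-acylation of the secondary alcohol; the C–O bond at the stereocentre is not broken, so (S) is retained and the methoxypyranone is inert to these conditions.

**Compound list**
1 | dimethyl 3-oxopentanedioate | COC(=O)CC(=O)CC(=O)OC | starting material
2 | dimethyl 2,4-dimethyl-3-oxopentanedioate (mixture of diastereomers) | COC(=O)C(C)C(=O)C(C)C(=O)OC | intermediate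
3 | 2,6-dimethoxy-3,5-dimethyl-4H-pyran-4-one | COc1oc(OC)c(C)c(=O)c1C | intermediate
4 | 1-bromo-8-chlorooctane | BrCCCCCCCCCl | starting material
5 | (S)-2-methyloxirane | C[C@H]1CO1 | starting material
6 | (8-chlorooctyl)magnesium bromide | ClCCCCCCCC[Mg]Br | intermediate
7 | (2S)-11-chloroundecan-2-ol | C[C@H](O)CCCCCCCCCCl | intermediate
8 | lithium (2S)-11-chloroundecan-2-olate | C[C@H](O[Li])CCCCCCCCCCl | intermediate
9 | lithium (2S)-11-lithioundecan-2-olate | C[C@H](O[Li])CCCCCCCCC[Li] | intermediate
10 | dilithium 2-alkyl-2,6-dimethoxy-2H-pyran-4-olate adduct (alkyl = (10S)-10-oxidoundecyl; either configuration at ring C-2) | C[C@H](O[Li])CCCCCCCCCC1(OC)OC(OC)=C(C)C(O[Li])=C1C | intermediate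
11 | 2-[(10S)-10-hydroxyundecyl]-6-methoxy-3,5-dimethyl-4H-pyran-4-one | COc1oc(CCCCCCCCC[C@H](C)O)c(C)c(=O)c1C | intermediate
12 | (2S)-11-(6-methoxy-3,5-dimethyl-4-oxo-4H-pyran-2-yl)undecan-2-yl acetate | COc1oc(CCCCCCCCC[C@H](C)OC(C)=O)c(C)c(=O)c1C | target

**Step count**
Total: 5 steps. Longest linear sequence: 4 steps (1 → 2 → 3 → 11 → 12, that is steps 1, 2, 4 and 5).

**Steps most likely to fail, with fallbacks**

Risk 1, step 4. The dianion may form incompletely or aggregate, it may add 1,2 to the carbonyl, or it may be quenched by the acidic lateral CH2 of the product. The fallback sets out from 7 and 3 and comes back at 11, using a soft, stabilised carbanion instead of the alkyllithium. Compound 7 is treated with PhSO2Na (NaI cat., DMF, 80 °C) to give (2S)-11-(phenylsulfonyl)undecan-2-ol F1. Its O,C-dianion (n-BuLi, 2 equiv, THF, –78 °C) is added to 3 in the same addition–elimination sense to give 2-[(10S)-10-hydroxy-1-(phenylsulfonyl)undecyl]-6-methoxy-3,5-dimethyl-4H-pyran-4-one F2, as both epimers at the sulfonyl carbon. Reductive desulfonylation of this vinylogous β-keto sulfone (SmI2, THF–MeOH, –78 °C) then gives 11.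

Risk 2, step 2. Oleum may char the substrate or cleave the esters instead of closing the ring. The fallback sets out from 2 and comes back at 3, building the ring stepwise. Half-saponification of 2 (KOH, 1 equiv, MeOH–H2O, 0 °C, cold acidification) gives 5-methoxy-2,4-dimethyl-3,5-dioxopentanoic acid F3, which is used at once. Activation of the acid (TFAA, CH2Cl2, 0 °C) lets the ester carbonyl oxygen close the ring, as in the closure of homophthalic half esters to 3-alkoxyisocoumarins, giving 4-hydroxy-6-methoxy-3,5-dimethyl-2H-pyran-2-one F4. Hard O-methylation at the lactone carbonyl oxygen (MeOTf, CH2Cl2, then aq NaHCO3), the usual way from 4-hydroxy-2-pyranones to 2-methoxy-4-pyranones, gives 3.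

Risk 3, step 3. Wurtz coupling during Grignard formation, or halohydrin formation from the epoxide, may lower the yield. The fallback sets out from 4 (through 6) and comes back at 7, setting the stereocentre by catalysis instead of from the chiral pool. Grignard reagent 6 is allylated with allyl bromide (CuI cat., THF, 0 °C) to give 11-chloroundec-1-ene F5. Tsuji–Wacker oxidation (PdCl2 cat., CuCl, O2, DMF–H2O, rt) gives 11-chloroundecan-2-one F6. A Prelog-selective alcohol dehydrogenase (ADH-A of Rhodococcus ruber, NADH cat., i-PrOH, buffer pH 7.5, 30 °C) then reduces the methyl ketone to the (S)-alcohol 7.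

**Further compounds**
F1 | step 4 | (2S)-11-(phenylsulfonyl)undecan-2-ol | C[C@H](O)CCCCCCCCCS(=O)(=O)c1ccccc1
F2 | step 4 | 2-[(10S)-10-hydroxy-1-(phenylsulfonyl)undecyl]-6-methoxy-3,5-dimethyl-4H-pyran-4-one (both epimers at the sulfonyl carbon) | COc1oc(C(CCCCCCCC[C@H](C)O)S(=O)(=O)c2ccccc2)c(C)c(=O)c1C
F3 | step 2 | 5-methoxy-2,4-dimethyl-3,5-dioxopentanoic acid | COC(=O)C(C)C(=O)C(C)C(O)=O
F4 | step 2 | 4-hydroxy-6-methoxy-3,5-dimethyl-2H-pyran-2-one | COc1oc(=O)c(C)c(O)c1C
F5 | step 3 | 11-chloroundec-1-ene | C=CCCCCCCCCCCl
F6 | step 3 | 11-chloroundecan-2-one | CC(=O)CCCCCCCCCCl
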